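## Retrosynthetic overview

1. The last bond made is C6–C7 (the sp2 ring carbon of ring A to the terminal CH of the polyene), by a Stille coupling of the sulfated ring A enol triflate 21 with the C31 nonaenyl stannane 20. Both partners are unprotected, so this step should give the target itself.
2. Enabling feature: in ring A, C6 lies between the quaternary C1 (gem-dimethyl) and the methyl-bearing C5. A C6 ketone can therefore enolize only towards C5, and its enol triflate is a single C5=C6 regioisomer with the leaving group on C6. C7 is a terminal E-vinyl CH that can carry tin.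
3. Both end rings come from one building block. Dearomatizing C-methylation of 2,6-dimethylphenol supplies all nine ring carbons; asymmetric epoxidation of the C2=C3 alkene and anti hydrolysis set (2R,3R); reductive triflation gives ring triflate 9. Compound 9 becomes ring B (step 8) and, after 3-O-sulfation, ring A (21).
4. Stannane 20: 9 plus stannyl dienol 11 (C6'–C7'), then phosphonium salt 13; C10 dialdehyde 16 plus stannyl phosphonate 15 (C11=C12); then Wittig union (C11'=C12').
5. Rings: no ring is closed. Both cyclohexenes are the carbocycle of the phenol; ring B is joined to the chain first, ring A last.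

Key step: step 15

Assumption: the target is drawn as the free hydrogen sulfate, so the sulfate monoesters 21 and 22 are written in that neutral form. In the flask they would be handled as tetrabutylammonium salts, the counter-ion being exchanged during work-up without changing the structures as drawn.

## Route

Step 1
Reactants: 1 2,6-dimethylphenol
Product: 3 2,6,6-trimethylcyclohexa-2,4-dien-1-one, via lithium 2,6-dimethylphenoxide 2 (not isolated)
Conditions: n-BuLi, toluene, 0 °C; then MeI, 135 °C (sealed vessel); distillation, used fresh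
Reagents that add atoms: methyl iodide, CI; n-butyllithium, [Li]CCCC (its lithium stays only in intermediate 2)
Why: Alkylative dearomatization (ortho C-methylation of a phenoxide): in toluene the tightly ion-paired lithium phenoxide 2 is alkylated on carbon at an ortho position that already bears a methyl group, which gives the non-aromatizable 6,6-dimethyl-2,4-dienone holding all nine carbons of an end ring (gem-dimethyl C1, methyl on C5, oxygen on C6 in carotenoid numbering), with no stereocenter formed.

Step 2
Reactants: 3 2,6,6-trimethylcyclohexa-2,4-dien-1-one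
Product: 4 (4S,5R)-4,5-epoxy-2,6,6-trimethylcyclohex-2-en-1-one
Conditions: (S,S)-Mn(salen)Cl [salen = N,N'-bis(3,5-di-tert-butylsalicylidene)cyclohexane-1,2-diamine dianion] (5 mol %), mCPBA, N-methylmorpholine N-oxide, CH2Cl2, -78 °C
Reagents that add atoms: meta-chloroperbenzoic acid, O=C(OO)c1cccc(Cl)c1
Why: Jacobsen–Katsuki epoxidation: the electrophilic oxo complex of pentavalent manganese attacks the cis-disubstituted, more electron-rich C4=C5 alkene and not the α-methyl enone alkene, and the substrate is a carbocyclic analogue of 2,2-dimethylchromene (cis-alkene flanked by a quaternary carbon and a conjugating sp2 carbon), so the chiral salen ligand should set both epoxide centers (4S,5R) by reagent control, the catalyst enantiomer being chosen by that analogy.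

Step 3
Reactants: 4 (4S,5R)-4,5-epoxy-2,6,6-trimethylcyclohex-2-en-1-one
Product: 5 (4R,5R)-4,5-dihydroxy-2,6,6-trimethylcyclohex-2-en-1-one
Conditions: HClO4 (cat.), THF/H2O, 0 °C
Reagents that add atoms: water, O
Why: Acid-catalysed anti opening of an epoxide by water: SN2-type attack occurs at the allylic carbon C4 and not at the neopentyl carbon C5, so C4 is inverted and C5 keeps its oxygen, which turns the (4S,5R)-epoxide into the trans-(4R,5R)-diol, that is (3R,2R) of the end group.

Step 4
Reactants: 5 (4R,5R)-4,5-dihydroxy-2,6,6-trimethylcyclohex-2-en-1-one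
Product: 6 (4R,5R)-2,6,6-trimethyl-4,5-bis(triethylsilyloxy)cyclohex-2-en-1-one
Conditions: TESOTf, 2,6-lutidine, CH2Cl2, -78 to 0 °C
Reagents that add atoms: triethylsilyl trifluoromethanesulfonate, CC[Si](CC)(CC)OS(=O)(=O)C(F)(F)F
Why: Silyl ether formation with a silyl triflate, reactive enough for the neopentyl-type 5-OH, masks both hydroxyls for the hydride and triflation step and touches no stereocenter.

Step 5
Reactants: 6 (4R,5R)-2,6,6-trimethyl-4,5-bis(triethylsilyloxy)cyclohex-2-en-1-one
Product: 8 (4R,5R)-2,6,6-trimethyl-4,5-bis(triethylsilyloxy)cyclohex-1-en-1-yl trifluoromethanesulfonate, via lithium enolate 7 (not isolated)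
Conditions: LiBH(s-Bu)3, THF, -78 °C; then N-(5-chloropyridin-2-yl)bis(trifluoromethanesulfonyl)imide, -78 to 0 °C
Reagents that add atoms: N-(5-chloropyridin-2-yl)bis(trifluoromethanesulfonyl)imide, O=S(=O)(N(c1ccc(Cl)cn1)S(=O)(=O)C(F)(F)F)C(F)(F)F; lithium tri-sec-butylborohydride, [Li+].CCC(C)[BH-](C(C)CC)C(C)CC (hydride; its lithium stays only in intermediate 7)
Why: Conjugate reduction with enolate trapping: the bulky hydride adds 1,4 to the β-unsubstituted enone whose carbonyl is shielded by the gem-dimethyl group, and O-triflation of the single possible enolate 7 places the triflate on C1 of a C1=C2 alkene (C6 and C5=C6 of the end group) without creating a stereocenter.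

Step 6
Reactants: 8 (4R,5R)-2,6,6-trimethyl-4,5-bis(triethylsilyloxy)cyclohex-1-en-1-yl trifluoromethanesulfonate
Product: 9 (4R,5R)-4,5-dihydroxy-2,6,6-trimethylcyclohex-1-en-1-yl trifluoromethanesulfonate
Conditions: HF·pyridine, THF, 0 °C to rt
Reagents that add atoms: none
Why: Fluoride-mediated cleavage of silyl ethers under mildly acidic conditions, which leave the alkenyl triflate untouched, frees the diol that serves both end groups.

Step 7
Reactants: 10 (E)-3-methylpent-2-en-4-yn-1-ol
Product: 11 (2E,4E)-3-methyl-5-(tributylstannyl)penta-2,4-dien-1-ol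
Conditions: Bu3SnH, PdCl2(PPh3)2 (cat.), THF, 0 °C
Reagents that add atoms: tributyltin hydride, CCCC[SnH](CCCC)CCCC
Why: Palladium-catalysed hydrostannation of a terminal alkyne: syn addition of tin and hydrogen across the 1,3-enyne should place tin on the terminal carbon and give the E-alkenylstannane, the existing 2E alkene being unaffected.

Step 8
Reactants: 9 (4R,5R)-4,5-dihydroxy-2,6,6-trimethylcyclohex-1-en-1-yl trifluoromethanesulfonate; 11 (2E,4E)-3-methyl-5-(tributylstannyl)penta-2,4-dien-1-ol
Product: 12 (2E,4E)-5-[(4R,5R)-4,5-dihydroxy-2,6,6-trimethylcyclohex-1-en-1-yl]-3-methylpenta-2,4-dien-1-ol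
Conditions: Pd2(dba)3 (cat.), AsPh3, NMP, 60 °C
Reagents that add atoms: none
Why: Stille coupling: oxidative addition of zerovalent palladium into the hindered enol triflate, transmetalation with retention of the E-alkenyl geometry and reductive elimination form the C6'–C7' bond of ring B, free hydroxyls being tolerated under these neutral conditions.

Step 9
Reactants: 12 (2E,4E)-5-[(4R,5R)-4,5-dihydroxy-2,6,6-trimethylcyclohex-1-en-1-yl]-3-methylpenta-2,4-dien-1-ol
Product: 13 [(2E,4E)-5-[(4R,5R)-4,5-dihydroxy-2,6,6-trimethylcyclohex-1-en-1-yl]-3-methylpenta-2,4-dien-1-yl]triphenylphosphonium bromide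
Conditions: PPh3·HBr, MeOH, 0 °C to rt; crystallization
Reagents that add atoms: triphenylphosphine hydrobromide, [Br-].[PH+](c1ccccc1)(c1ccccc1)c1ccccc1
Why: Phosphonium salt formation from an allylic alcohol: protonation and ionization give a ring-conjugated pentadienyl cation that triphenylphosphine captures at the primary terminus, the non-allylic secondary ring hydroxyls being inert, as in the standard preparation of hydroxylated C15 Wittig salts.

Step 10
Reactants: 11 (2E,4E)-3-methyl-5-(tributylstannyl)penta-2,4-dien-1-ol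
Product: 14 tributyl[(1E,3E)-5-bromo-3-methylpenta-1,3-dien-1-yl]stannane
Conditions: CBr4, PPh3, 2,6-lutidine, CH2Cl2, -20 °C
Reagents that add atoms: carbon tetrabromide, BrC(Br)(Br)Br
Why: Appel bromination converts the primary allylic alcohol into the bromide by SN2 displacement of the oxyphosphonium leaving group under buffered, acid-free conditions that spare the alkenylstannane.

Step 11
Reactants: 14 tributyl[(1E,3E)-5-bromo-3-methylpenta-1,3-dien-1-yl]stannane
Product: 15 diethyl [(2E,4E)-3-methyl-5-(tributylstannyl)penta-2,4-dien-1-yl]phosphonate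
Conditions: P(OEt)3 (neat), 80 °C
Reagents that add atoms: triethyl phosphite, CCOP(OCC)OCC
Why: Michaelis–Arbuzov reaction: SN2 attack of the phosphite on the primary allylic bromide and dealkylation by bromide give the dienylphosphonate.

Step 12
Reactants: 15 diethyl [(2E,4E)-3-methyl-5-(tributylstannyl)penta-2,4-dien-1-yl]phosphonate; 16 (2E,4E,6E)-2,7-dimethylocta-2,4,6-trienedial
Product: 18 (2E,4E,6E,8E,10E,12E)-2,7,11-trimethyl-13-(tributylstannyl)trideca-2,4,6,8,10,12-hexaenal, via sodium phosphonate carbanion 17 (not isolated)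
Conditions: NaN(SiMe3)2, THF, -78 °C; then added to 16 (3 equiv), -78 to 0 °C
Reagents that add atoms: sodium bis(trimethylsilyl)amide, C[Si](C)(C)[N-][Si](C)(C)C.[Na+] (its sodium stays only in intermediate 17)
Why: Horner–Wadsworth–Emmons olefination: the conjugation-stabilized phosphonate carbanion 17, added to an excess of the symmetrical dialdehyde, should react once and give the new disubstituted alkene (C11=C12) with E geometry.

Step 13
Reactants: 13 [(2E,4E)-5-[(4R,5R)-4,5-dihydroxy-2,6,6-trimethylcyclohex-1-en-1-yl]-3-methylpenta-2,4-dien-1-yl]triphenylphosphonium bromide; 18 (2E,4E,6E,8E,10E,12E)-2,7,11-trimethyl-13-(tributylstannyl)trideca-2,4,6,8,10,12-hexaenal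
Product: 20 (1R,2R)-3,3,5-trimethyl-4-[(1E,3E,5E,7E,9E,11E,13E,15E,17E)-3,7,12,16-tetramethyl-18-(tributylstannyl)octadeca-1,3,5,7,9,11,13,15,17-nonaen-1-yl]cyclohex-4-ene-1,2-diol, via phosphonium ylide 19 (not isolated)
Conditions: NaOMe, MeOH/CH2Cl2, 0 °C to rt; then EtOH, 70 °C, dark
Reagents that add atoms: none
Why: Wittig olefination of the classic C15 plus aldehyde type, run under protic methoxide conditions that tolerate the free diol; the semi-stabilized allylic ylide 19 forms the C11'=C12' alkene and brief heating should equilibrate any 11'Z isomer to the all-E polyene.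

Step 14
Reactants: 9 (4R,5R)-4,5-dihydroxy-2,6,6-trimethylcyclohex-1-en-1-yl trifluoromethanesulfonate
Product: 21 (4R,5R)-5-hydroxy-2,6,6-trimethyl-4-(sulfooxy)cyclohex-1-en-1-yl trifluoromethanesulfonate
Conditions: SO3·pyridine (1.1 equiv), pyridine, 0 °C; NaHCO3 (aq), Bu4NHSO4 work-up
Reagents that add atoms: sulfur trioxide pyridine complex, O=S(=O)([O-])[n+]1ccccc1
Why: O-Sulfation with a sulfur trioxide amine complex under steric control: the 4-OH (C3 of the end group), flanked by a methylene, should react in preference to the 5-OH (C2), which is shielded by the adjacent gem-dimethyl carbon, and no stereocenter is touched.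

Step 15
Reactants: 20 (1R,2R)-3,3,5-trimethyl-4-[(1E,3E,5E,7E,9E,11E,13E,15E,17E)-3,7,12,16-tetramethyl-18-(tributylstannyl)octadeca-1,3,5,7,9,11,13,15,17-nonaen-1-yl]cyclohex-4-ene-1,2-diol; 21 (4R,5R)-5-hydroxy-2,6,6-trimethyl-4-(sulfooxy)cyclohex-1-en-1-yl trifluoromethanesulfonate
Product: 22 (2R,3R,2'R,3'R)-2,2',3'-trihydroxy-β,β-caroten-3-yl hydrogen sulfate (CNP0229621.3)
Conditions: Pd2(dba)3 (cat.), AsPh3, NMP, 55 °C, dark, argon; cation exchange on work-up
Reagents that add atoms: none
Why: Zerovalent palladium inserts into the C6–O bond of the enol triflate of 21, the E-alkenyl group migrates from tin to palladium at C7 with retention, and reductive elimination forms the C6–C7 bond, completing the eleven-double-bond chromophore and the C40 skeleton in the last operation. The closest known reaction type is the Stille coupling of 2,6,6-trimethylcyclohex-1-enyl triflates with dienyl and tetraenyl stannanes used for retinoids, run with AsPh3 as a weakly bound ligand in NMP so that transmetalation to the hindered tetrasubstituted alkenylpalladium is fast. No ring is closed and no stereocenter is created; the four carbinol centers arrive intact in the two fragments. The step needs chemoselectivity (only the C–OTf bond reacts while the sulfate monoester anion and three free secondary hydroxyls are bystanders under neutral, base-free conditions) and retention of all nine E double bonds of the chain, which the stereospecific transmetalation, moderate temperature and exclusion of light and acid should secure. Regiochemistry is fixed in advance because C1 is quaternary, so the triflate sits on C6 of a C5=C6 enol and nowhere else. Carrying the sulfate in on ring A also settles the only difference between the two ends without any late differentiation of four hydroxyls.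

## Compound list

1 | 2,6-dimethylphenol | Cc1cccc(C)c1O | starting material
2 | lithium 2,6-dimethylphenoxide | [Li+].[O-]c1c(C)cccc1C | intermediate
3 | 2,6,6-trimethylcyclohexa-2,4-dien-1-one | CC1=CC=CC(C)(C)C1=O | intermediate
4 | (4S,5R)-4,5-epoxy-2,6,6-trimethylcyclohex-2-en-1-one [(1R,6S)-2,2,4-trimethyl-7-oxabicyclo[4.1.0]hept-4-en-3-one] | O=C1C(C)=C[C@@H]2O[C@@H]2C1(C)C | intermediate
5 | (4R,5R)-4,5-dihydroxy-2,6,6-trimethylcyclohex-2-en-1-one | O=C1C(C)=C[C@@H](O)[C@H](O)C1(C)C | intermediate
6 | (4R,5R)-2,6,6-trimethyl-4,5-bis(triethylsilyloxy)cyclohex-2-en-1-one | O=C1C(C)=C[C@@H](O[Si](CC)(CC)CC)[C@H](O[Si](CC)(CC)CC)C1(C)C | intermediate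
7 | lithium (4R,5R)-2,6,6-trimethyl-4,5-bis(triethylsilyloxy)cyclohex-1-en-1-olate | [Li+].[O-]C1=C(C)C[C@@H](O[Si](CC)(CC)CC)[C@H](O[Si](CC)(CC)CC)C1(C)C | intermediate
8 | (4R,5R)-2,6,6-trimethyl-4,5-bis(triethylsilyloxy)cyclohex-1-en-1-yl trifluoromethanesulfonate | O=S(=O)(OC1=C(C)C[C@@H](O[Si](CC)(CC)CC)[C@H](O[Si](CC)(CC)CC)C1(C)C)C(F)(F)F | intermediate
9 | (4R,5R)-4,5-dihydroxy-2,6,6-trimethylcyclohex-1-en-1-yl trifluoromethanesulfonate | O=S(=O)(OC1=C(C)C[C@@H](O)[C@H](O)C1(C)C)C(F)(F)F | intermediate
10 | (E)-3-methylpent-2-en-4-yn-1-ol | C#C/C(C)=C/CO | starting material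
11 | (2E,4E)-3-methyl-5-(tributylstannyl)penta-2,4-dien-1-ol | CCCC[Sn](CCCC)(CCCC)/C=C/C(C)=C/CO | intermediate
12 | (2E,4E)-5-[(4R,5R)-4,5-dihydroxy-2,6,6-trimethylcyclohex-1-en-1-yl]-3-methylpenta-2,4-dien-1-ol | OC/C=C(C)/C=C/C1=C(C)C[C@@H](O)[C@H](O)C1(C)C | intermediate
13 | [(2E,4E)-5-[(4R,5R)-4,5-dihydroxy-2,6,6-trimethylcyclohex-1-en-1-yl]-3-methylpenta-2,4-dien-1-yl]triphenylphosphonium bromide | [Br-].C(/C=C(C)/C=C/C1=C(C)C[C@@H](O)[C@H](O)C1(C)C)[P+](c1ccccc1)(c1ccccc1)c1ccccc1 | intermediate
14 | tributyl[(1E,3E)-5-bromo-3-methylpenta-1,3-dien-1-yl]stannane | CCCC[Sn](CCCC)(CCCC)/C=C/C(C)=C/CBr | intermediate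
15 | diethyl [(2E,4E)-3-methyl-5-(tributylstannyl)penta-2,4-dien-1-yl]phosphonate | CCOP(=O)(OCC)C/C=C(C)/C=C/[Sn](CCCC)(CCCC)CCCC | intermediate
16 | (2E,4E,6E)-2,7-dimethylocta-2,4,6-trienedial | O=C/C(C)=C/C=C/C=C(C)/C=O | starting material
17 | sodium salt of the carbanion of phosphonate 15 | CCOP(=O)(OCC)[CH-]/C=C(C)/C=C/[Sn](CCCC)(CCCC)CCCC.[Na+] | intermediate
18 | (2E,4E,6E,8E,10E,12E)-2,7,11-trimethyl-13-(tributylstannyl)trideca-2,4,6,8,10,12-hexaenal | O=C/C(C)=C/C=C/C=C(C)/C=C/C=C(C)/C=C/[Sn](CCCC)(CCCC)CCCC | intermediate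
19 | phosphonium ylide of salt 13 | [CH-](/C=C(C)/C=C/C1=C(C)C[C@@H](O)[C@H](O)C1(C)C)[P+](c1ccccc1)(c1ccccc1)c1ccccc1 | intermediate
20 | (1R,2R)-3,3,5-trimethyl-4-[(1E,3E,5E,7E,9E,11E,13E,15E,17E)-3,7,12,16-tetramethyl-18-(tributylstannyl)octadeca-1,3,5,7,9,11,13,15,17-nonaen-1-yl]cyclohex-4-ene-1,2-diol | CC1=C(/C=C/C(C)=C/C=C/C(C)=C/C=C/C=C(C)/C=C/C=C(C)/C=C/[Sn](CCCC)(CCCC)CCCC)C(C)(C)[C@@H](O)[C@H](O)C1 | intermediate
21 | (4R,5R)-5-hydroxy-2,6,6-trimethyl-4-(sulfooxy)cyclohex-1-en-1-yl trifluoromethanesulfonate | O=S(=O)(OC1=C(C)C[C@@H](OS(=O)(=O)O)[C@H](O)C1(C)C)C(F)(F)F | intermediate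
22 | (2R,3R,2'R,3'R)-2,2',3'-trihydroxy-β,β-caroten-3-yl hydrogen sulfate (CNP0229621.3) | CC1=C(/C=C/C(C)=C/C=C/C(C)=C/C=C/C=C(C)/C=C/C=C(C)/C=C/C2=C(C)C[C@@H](OS(=O)(=O)O)[C@H](O)C2(C)C)C(C)(C)[C@@H](O)[C@H](O)C1 | target

## Step count and risks

Total step count: 15. Longest linear sequence: 10 steps (steps 1, 2, 3, 4, 5, 6, 8, 9, 13, 15).

Steps most likely to fail:

Step 15. Oxidative addition at the hindered, anionic triflate may be slow, so that protodestannylation and E/Z scrambling of the long stannane 20 compete with coupling. Fallback: setting out from 21 and the shorter stannane 18, a Stille coupling (Pd2(dba)3, AsPh3, NMP, 55 °C) would give the sulfated C25 apo-aldehyde F1. Wittig olefination of F1 with the ylide from the ring B salt 13 (NaOMe, MeOH/CH2Cl2, then thermal equilibration) would close C11'=C12' and come back to the route at 22; the C6–C7 bond is then made on a small hexaenyl stannane and the final union is an olefination.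

Step 14. Discrimination between the two secondary hydroxyls may be insufficient, leading to sulfation at the 5-OH and to double sulfation. Fallback: setting out from epoxide 4, opening with benzoic acid (PhCO2H, PhCO2Cs cat., DMF, 50 °C; anti attack at allylic C4) would give the hydroxy benzoate F2, in which the two oxygens are told apart by the ring opening itself. TESOTf/2,6-lutidine would give the silyl ether F3, and LiBH(s-Bu)3 followed by the pyridyl triflimide the enol triflate F4. K2CO3 in MeOH at 0 °C would remove the benzoate to give the mono-alcohol F5, and SO3·pyridine would sulfate its only free hydroxyl to give the silyl sulfate F6. HF·pyridine would then remove the silyl group and come back to the route at 21.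

Step 2. Facial selectivity may be poor, or oxidation of the enone alkene may compete, on this electron-poor diene. Fallback: setting out from 3, mCPBA (CH2Cl2, 0 °C) would give the racemic epoxide F7 and dilute aqueous acid the racemic trans-diol F8. Lipase-catalysed acylation (Candida antarctica lipase B, vinyl acetate) should, by the usual empirical preference for secondary alcohols, acylate the (4R)-alcohol to give the monoacetate F9, separable from the unreacted (4S,5S)-diol. K2CO3/MeOH on F9 would come back to the route at 5.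

Further compounds

F1 | step 15 | (1R,6R)-6-hydroxy-3,5,5-trimethyl-4-[(1E,3E,5E,7E,9E,11E)-3,7,12-trimethyl-13-oxotrideca-1,3,5,7,9,11-hexaen-1-yl]cyclohex-3-en-1-yl hydrogen sulfate (sulfated C25 apo-aldehyde) | O=C/C(C)=C/C=C/C=C(C)/C=C/C=C(C)/C=C/C1=C(C)C[C@@H](OS(=O)(=O)O)[C@H](O)C1(C)C
F2 | step 14 | (4R,5R)-4-benzoyloxy-5-hydroxy-2,6,6-trimethylcyclohex-2-en-1-one | O=C1C(C)=C[C@@H](OC(=O)c2ccccc2)[C@H](O)C1(C)C
F3 | step 14 | (4R,5R)-4-benzoyloxy-2,6,6-trimethyl-5-(triethylsilyloxy)cyclohex-2-en-1-one | O=C1C(C)=C[C@@H](OC(=O)c2ccccc2)[C@H](O[Si](CC)(CC)CC)C1(C)C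
F4 | step 14 | (4R,5R)-4-benzoyloxy-2,6,6-trimethyl-5-(triethylsilyloxy)cyclohex-1-en-1-yl trifluoromethanesulfonate | O=S(=O)(OC1=C(C)C[C@@H](OC(=O)c2ccccc2)[C@H](O[Si](CC)(CC)CC)C1(C)C)C(F)(F)F
F5 | step 14 | (4R,5R)-4-hydroxy-2,6,6-trimethyl-5-(triethylsilyloxy)cyclohex-1-en-1-yl trifluoromethanesulfonate | O=S(=O)(OC1=C(C)C[C@@H](O)[C@H](O[Si](CC)(CC)CC)C1(C)C)C(F)(F)F
F6 | step 14 | (4R,5R)-2,6,6-trimethyl-4-(sulfooxy)-5-(triethylsilyloxy)cyclohex-1-en-1-yl trifluoromethanesulfonate | O=S(=O)(OC1=C(C)C[C@@H](OS(=O)(=O)O)[C@H](O[Si](CC)(CC)CC)C1(C)C)C(F)(F)F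
F7 | step 2 | racemic 4,5-epoxy-2,6,6-trimethylcyclohex-2-en-1-one (cis-fused, both enantiomers) | O=C1C(C)=CC2OC2C1(C)C
F8 | step 2 | racemic trans-4,5-dihydroxy-2,6,6-trimethylcyclohex-2-en-1-one (both enantiomers) | O=C1C(C)=CC(O)C(O)C1(C)C
F9 | step 2 | (4R,5R)-4-acetoxy-5-hydroxy-2,6,6-trimethylcyclohex-2-en-1-one | O=C1C(C)=C[C@@H](OC(C)=O)[C@H](O)C1(C)C
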